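**Plan**

1. Retrosynthetic cuts, in order: the C15/C19 methyl esters and the C13 silyl ether; C8=C17 (Wittig on a C8 ketone); C8=O and C9–H (hydroboration/oxidation of a C8=C9 alkene); C9–C11 (Negishi coupling of a C9 enol triflate with a C11 alkylzinc from (R)-mevalonolactone); C5–H (from C5–OH via C5=C6); then C4–C5 (aldol), C2=C3 (Wittig) and C10–C1 (Michael) back to an achiral enoate-dione.
2. Enabling feature: C10 is quaternary and its ring-B neighbours C5 and C9 can both be carbonyls, so ring B is a mirror-symmetric 2-methylcyclohexane-1,3-dione. C4 (Me, CO2Me) is an ester α-carbon bonded to C5, so C4–C5 is a latent aldol bond; closing ring A onto one of the two enantiotopic carbonyls sets C10, C5 and C4 together.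
3. Forward order: ring B is bought as the dione; the C1–C4 chain is attached; ring A is closed last by a copper hydride reductive aldol; C5 is deoxygenated; the spared C9 ketone becomes the side-chain attachment point and C8 then becomes the methylidene carbon.
4. Stereochemistry: C10 and C4 (and the temporary C5 carbinol) come from the chiral copper hydride catalyst and the closed aldol transition state; C5–H from α-face hydrogenation; C9 from α-face hydroboration and the equatorial preference next to the C8 ketone; C13 is bought with (R)-mevalonolactone.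

Key step: step 3

Locants C1–C20 in the prose are labdane positions (C4 carries Me and the ester, C5/C10 are the ring-fusion carbons, C8 the methylidene, C9 the side chain, C13 the carbinol); β is the face of the C10 methyl.

Step 3 is written for the ligand enantiomer that directs attack to the carbonyl that gives the (1S,4aS,8aR) ketol; the sense of induction would be fixed in the first run.

**Route**

Step 1
Reactants: 1 2-methylcyclohexane-1,3-dione; 2 acrolein
Product: 3 3-(1-methyl-2,6-dioxocyclohexyl)propanal
Conditions: H2O, rt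
Reagents that add atoms: none
Why: Michael addition of the cyclic 1,3-dione through C2 to acrolein in water should give the C-alkylated triketone and create the (still prochiral) quaternary C10 with the C1–C3 arm.

Step 2
Reactants: 3 3-(1-methyl-2,6-dioxocyclohexyl)propanal; 4 methyl 2-(triphenylphosphoranylidene)propanoate
Product: 5 methyl (2E)-2-methyl-5-(1-methyl-2,6-dioxocyclohexyl)pent-2-enoate
Conditions: CH2Cl2, rt to 40 °C
Reagents that add atoms: none
Why: Wittig olefination with the stabilised ylide should take the aldehyde only (the neopentylic ketones are inert) and install C4 with its methyl and ester as the (E)-enoate.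

Step 3
Reactants: 5 methyl (2E)-2-methyl-5-(1-methyl-2,6-dioxocyclohexyl)pent-2-enoate
Product: 7 methyl (1S,4aS,8aR)-8a-hydroxy-1,4a-dimethyl-5-oxodecahydronaphthalene-1-carboxylate, via silyl ether 6 (not isolated)
Conditions: Cu(OAc)2·H2O (5 mol %), DTBM-SEGPHOS (5.5 mol %, its enantiomer chosen for the (1S,4aS,8aR) ketol), (EtO)2MeSiH (2 equiv), toluene, 0 °C to rt; then 1 M HCl, THF, 0 °C
Reagents that add atoms: none
Why: The ligated copper hydride formed from Cu(OAc)2 and the silane should add hydride to C3 of the enoate to give a copper ester enolate at C4, which attacks one of the two enantiotopic ring-B carbonyls (C5); the copper aldolate is then silylated by the silane, which regenerates the hydride. The closest known reaction type is the copper hydride-catalysed desymmetrising reductive aldol cyclisation of β-monosubstituted enoates tethered to 2-methylcycloalkane-1,3-diones; the present substrate differs only by the α-methyl group that makes C4 quaternary. Ring A closes by a 6-(enolexo)-exo-trig aldol addition through a chair in which the C1–C3 tether spans C10 and C4. C10 is fixed by the chiral bisphosphine, which decides which carbonyl is attacked; C5 follows from the tether, which reaches only the carbonyl face on its own side and so gives the cis-fused ketol (OH cis to the C10 methyl); C4 follows from the copper-bridged closed chair, which holds the ester carbonyl gauche to the carbinol oxygen and avoids a 1,3-diaxial contact between the C4 and C10 methyl groups, so that CO2Me ends cis to OH and to the C10 methyl. The step needs conjugate reduction to outrun 1,2-hydrosilylation of the ketones and ring closure to outrun silylation of the enolate; both ketones are flanked by the quaternary C10 and are slow toward copper hydride, and the enolate is generated five atoms from the carbonyl it attacks.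

Step 4
Reactants: 7 methyl (1S,4aS,8aR)-8a-hydroxy-1,4a-dimethyl-5-oxodecahydronaphthalene-1-carboxylate
Product: 8 methyl (1S,4aS)-1,4a-dimethyl-5-oxo-1,2,3,4,4a,5,6,7-octahydronaphthalene-1-carboxylate
Conditions: SOCl2, pyridine, CH2Cl2, −20 to 0 °C
Reagents that add atoms: none
Why: E2 dehydration of the tertiary chlorosulfite can only run toward C6, because C4 and C10 carry no hydrogen, and low temperature with pyridine should suppress cationic methyl shifts and retro-aldol cleavage.

Step 5
Reactants: 8 methyl (1S,4aS)-1,4a-dimethyl-5-oxo-1,2,3,4,4a,5,6,7-octahydronaphthalene-1-carboxylate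
Product: 9 methyl (1S,4aS,8aR)-1,4a-dimethyl-5-oxodecahydronaphthalene-1-carboxylate
Conditions: H2 (1–4 atm), 10% Pd/C, EtOAc/AcOH, rt
Reagents that add atoms: none
Why: Catalytic hydrogenation should deliver hydrogen to the α-face of C5=C6, away from the β-oriented C10 methyl and C4 ester, and so give the trans ring fusion (5α-H) as in 4,4-disubstituted Δ5 steroids.

Step 6
Reactants: 10 (R)-mevalonolactone
Product: 12 methyl (R)-3,5-dihydroxy-3-methylpentanoate, via potassium mevalonate 11 (not isolated)
Conditions: KOH (1.0 equiv), H2O, rt; evaporate; MeI, DMF, rt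
Reagents that add atoms: potassium hydroxide [K+].[OH-]; iodomethane CI
Why: Saponification of the lactone followed by O-alkylation of the carboxylate should open the ring without touching the C13 stereocentre and leave the two chain ends differentiated.

Step 7
Reactants: 12 methyl (R)-3,5-dihydroxy-3-methylpentanoate
Product: 13 methyl (S)-3-hydroxy-5-iodo-3-methylpentanoate
Conditions: I2, PPh3, imidazole, CH2Cl2, 0 °C
Reagents that add atoms: iodine II
Why: The Appel reaction is selective for the primary alcohol over the tertiary one and also removes the hydroxyl that could re-lactonise.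

Step 8
Reactants: 13 methyl (S)-3-hydroxy-5-iodo-3-methylpentanoate
Product: 14 methyl (S)-5-iodo-3-methyl-3-(triethylsilyloxy)pentanoate
Conditions: Et3SiOTf, 2,6-lutidine, CH2Cl2, −78 to 0 °C
Reagents that add atoms: triethylsilyl trifluoromethanesulfonate CC[Si](CC)(CC)OS(=O)(=O)C(F)(F)F
Why: Silyl triflate silylation is the standard way to cap a tertiary alcohol, and the ether blocks protonolysis of the zinc reagent and retro-aldol of the β-hydroxy ester under the later basic steps.

Step 9
Reactants: 9 methyl (1S,4aS,8aR)-1,4a-dimethyl-5-oxodecahydronaphthalene-1-carboxylate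
Product: 16 methyl (1S,4aS,8aR)-1,4a-dimethyl-5-{[(trifluoromethyl)sulfonyl]oxy}-1,2,3,4,4a,7,8,8a-octahydronaphthalene-1-carboxylate, via potassium enolate 15 (not isolated)
Conditions: KN(SiMe3)2, THF, −78 °C; then PhNTf2, −78 to 0 °C
Reagents that add atoms: N-phenylbis(trifluoromethanesulfonimide) O=S(=O)(N(c1ccccc1)S(=O)(=O)C(F)(F)F)C(F)(F)F
Why: The C9 ketone can enolise only toward C8 (C10 is quaternary and the C4 ester has no α-hydrogen), so O-triflation should give a single C8=C9 enol triflate.

Step 10
Reactants: 14 methyl (S)-5-iodo-3-methyl-3-(triethylsilyloxy)pentanoate; 16 methyl (1S,4aS,8aR)-1,4a-dimethyl-5-{[(trifluoromethyl)sulfonyl]oxy}-1,2,3,4,4a,7,8,8a-octahydronaphthalene-1-carboxylate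
Product: 18 methyl (1S,4aS,8aR)-5-[(3R)-5-methoxy-3-methyl-5-oxo-3-(triethylsilyloxy)pentyl]-1,4a-dimethyl-1,2,3,4,4a,7,8,8a-octahydronaphthalene-1-carboxylate, via alkylzinc iodide 17 (not isolated)
Conditions: Zn dust (activated with BrCH2CH2Br and Me3SiCl), LiCl, THF, 40 °C; then 16, Pd(OAc)2 (5 mol %), SPhos (10 mol %), THF/NMP, 50 °C
Reagents that add atoms: none
Why: Zinc insertion into the primary iodide tolerates the ester and silyl ether, and Negishi coupling of the alkylzinc with the alkenyl triflate should form the C9–C11 bond and bring in the intact C13 stereocentre.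

Step 11
Reactants: 18 methyl (1S,4aS,8aR)-5-[(3R)-5-methoxy-3-methyl-5-oxo-3-(triethylsilyloxy)pentyl]-1,4a-dimethyl-1,2,3,4,4a,7,8,8a-octahydronaphthalene-1-carboxylate
Product: 20 methyl (1S,4aS,5R,6R,8aR)-6-hydroxy-5-[(3R)-5-methoxy-3-methyl-5-oxo-3-(triethylsilyloxy)pentyl]-1,4a-dimethyldecahydronaphthalene-1-carboxylate, via alkylborane 19 (not isolated)
Conditions: BH3·SMe2, THF, 0 °C to rt; then NaBO3·4H2O, THF/H2O, rt
Reagents that add atoms: sodium perborate [Na+].[Na+].O[B-]1(O)OO[B-](O)(O)OO1
Why: Hydroboration should place boron on the less substituted C8 and deliver hydrogen to C9 from the α-face opposite the axial C10 methyl (9α-H, side chain β), and the mild perborate oxidation spares the methyl esters.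

Step 12
Reactants: 20 methyl (1S,4aS,5R,6R,8aR)-6-hydroxy-5-[(3R)-5-methoxy-3-methyl-5-oxo-3-(triethylsilyloxy)pentyl]-1,4a-dimethyldecahydronaphthalene-1-carboxylate
Product: 21 methyl (1S,4aS,5R,8aR)-5-[(3R)-5-methoxy-3-methyl-5-oxo-3-(triethylsilyloxy)pentyl]-1,4a-dimethyl-6-oxodecahydronaphthalene-1-carboxylate
Conditions: Dess–Martin periodinane, NaHCO3, CH2Cl2, rt
Reagents that add atoms: none
Why: Buffered Dess–Martin oxidation of the secondary alcohol should give the C8 ketone with the C9 side chain in its stable equatorial position, so any C9 epimer from step 11 would converge here or in step 13.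

Step 13
Reactants: 21 methyl (1S,4aS,5R,8aR)-5-[(3R)-5-methoxy-3-methyl-5-oxo-3-(triethylsilyloxy)pentyl]-1,4a-dimethyl-6-oxodecahydronaphthalene-1-carboxylate
Product: 22 methyl (1S,4aR,5S,8aR)-5-[(3R)-5-methoxy-3-methyl-5-oxo-3-(triethylsilyloxy)pentyl]-1,4a-dimethyl-6-methylidenedecahydronaphthalene-1-carboxylate
Conditions: Ph3PCH3Br, KOt-Bu, toluene, rt to 80 °C
Reagents that add atoms: methyltriphenylphosphonium bromide C[P+](c1ccccc1)(c1ccccc1)c1ccccc1.[Br-]
Why: Wittig methylenation of 8-oxo decalins of this type is well precedented, the ylide ignores the esters, and any enolisation can only return the equatorial C9 epimer.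

Step 14
Reactants: 22 methyl (1S,4aR,5S,8aR)-5-[(3R)-5-methoxy-3-methyl-5-oxo-3-(triethylsilyloxy)pentyl]-1,4a-dimethyl-6-methylidenedecahydronaphthalene-1-carboxylate
Product: 23 methyl (1S,4aR,5S,8aR)-5-[(3R)-3-hydroxy-5-methoxy-3-methyl-5-oxopentyl]-1,4a-dimethyl-6-methylidenedecahydronaphthalene-1-carboxylate
Conditions: HF·pyridine, pyridine, THF, 0 °C to rt
Reagents that add atoms: none
Why: Buffered fluoride desilylation should free the tertiary alcohol without generating an alkoxide (no retro-aldol) and without isomerising the exocyclic alkene.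

Step 15
Reactants: 23 methyl (1S,4aR,5S,8aR)-5-[(3R)-3-hydroxy-5-methoxy-3-methyl-5-oxopentyl]-1,4a-dimethyl-6-methylidenedecahydronaphthalene-1-carboxylate
Product: 25 (1S,4aR,5S,8aR)-5-[(3R)-4-carboxy-3-hydroxy-3-methylbutyl]-1,4a-dimethyl-6-methylidenedecahydronaphthalene-1-carboxylic acid, via disodium dicarboxylate 24 (not isolated)
Conditions: NaSEt (excess), DMF, 60 °C; then 1 M HCl (work-up)
Reagents that add atoms: none
Why: Thiolate SN2 attack at the O-methyl carbons cleaves both esters, including the axial neopentylic C19 ester that resists saponification, under conditions too weakly basic to deprotonate the tertiary alcohol.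

**Compound list**

1 | 2-methylcyclohexane-1,3-dione | CC1C(=O)CCCC1=O | starting material
2 | acrolein | C=CC=O | starting material
3 | 3-(1-methyl-2,6-dioxocyclohexyl)propanal | O=CCCC1(C)C(=O)CCCC1=O | intermediate
4 | methyl 2-(triphenylphosphoranylidene)propanoate | COC(=O)C(C)=P(c1ccccc1)(c1ccccc1)c1ccccc1 | starting material
5 | methyl (2E)-2-methyl-5-(1-methyl-2,6-dioxocyclohexyl)pent-2-enoate | COC(=O)/C(C)=C/CCC1(C)C(=O)CCCC1=O | intermediate
6 | methyl (1S,4aS,8aR)-8a-{[diethoxy(methyl)silyl]oxy}-1,4a-dimethyl-5-oxodecahydronaphthalene-1-carboxylate | O=C1CCC[C@@]2(O[Si](C)(OCC)OCC)[C@]1(C)CCC[C@]2(C)C(=O)OC | intermediate (not isolated)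
7 | methyl (1S,4aS,8aR)-8a-hydroxy-1,4a-dimethyl-5-oxodecahydronaphthalene-1-carboxylate | O=C1CCC[C@@]2(O)[C@]1(C)CCC[C@]2(C)C(=O)OC | intermediate
8 | methyl (1S,4aS)-1,4a-dimethyl-5-oxo-1,2,3,4,4a,5,6,7-octahydronaphthalene-1-carboxylate | O=C1CCC=C2[C@]1(C)CCC[C@]2(C)C(=O)OC | intermediate
9 | methyl (1S,4aS,8aR)-1,4a-dimethyl-5-oxodecahydronaphthalene-1-carboxylate | O=C1CCC[C@@H]2[C@]1(C)CCC[C@]2(C)C(=O)OC | intermediate
10 | (R)-mevalonolactone | O=C1C[C@](C)(O)CCO1 | starting material
11 | potassium (R)-3,5-dihydroxy-3-methylpentanoate | [K+].[O-]C(=O)C[C@](C)(O)CCO | intermediate (not isolated)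
12 | methyl (R)-3,5-dihydroxy-3-methylpentanoate | COC(=O)C[C@](C)(O)CCO | intermediate
13 | methyl (S)-3-hydroxy-5-iodo-3-methylpentanoate | COC(=O)C[C@](C)(O)CCI | intermediate
14 | methyl (S)-5-iodo-3-methyl-3-(triethylsilyloxy)pentanoate | COC(=O)C[C@](C)(O[Si](CC)(CC)CC)CCI | intermediate
15 | potassium enolate of 9 (C8=C9–OK) | [K+].[O-]C1=CCC[C@@H]2[C@]1(C)CCC[C@]2(C)C(=O)OC | intermediate (not isolated)
16 | methyl (1S,4aS,8aR)-1,4a-dimethyl-5-{[(trifluoromethyl)sulfonyl]oxy}-1,2,3,4,4a,7,8,8a-octahydronaphthalene-1-carboxylate | O=S(=O)(OC1=CCC[C@@H]2[C@]1(C)CCC[C@]2(C)C(=O)OC)C(F)(F)F | intermediate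
17 | [(S)-5-methoxy-3-methyl-5-oxo-3-(triethylsilyloxy)pentyl]zinc iodide | COC(=O)C[C@](C)(O[Si](CC)(CC)CC)CC[Zn]I | intermediate (not isolated)
18 | methyl (1S,4aS,8aR)-5-[(3R)-5-methoxy-3-methyl-5-oxo-3-(triethylsilyloxy)pentyl]-1,4a-dimethyl-1,2,3,4,4a,7,8,8a-octahydronaphthalene-1-carboxylate | COC(=O)C[C@](C)(O[Si](CC)(CC)CC)CCC1=CCC[C@@H]2[C@]1(C)CCC[C@]2(C)C(=O)OC | intermediate
19 | C8 alkylborane of 18 (8α-BH2, 9α-H) | COC(=O)C[C@](C)(O[Si](CC)(CC)CC)CC[C@H]1[C@H](B)CC[C@@H]2[C@]1(C)CCC[C@]2(C)C(=O)OC | intermediate (not isolated)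
20 | methyl (1S,4aS,5R,6R,8aR)-6-hydroxy-5-[(3R)-5-methoxy-3-methyl-5-oxo-3-(triethylsilyloxy)pentyl]-1,4a-dimethyldecahydronaphthalene-1-carboxylate | COC(=O)C[C@](C)(O[Si](CC)(CC)CC)CC[C@H]1[C@H](O)CC[C@@H]2[C@]1(C)CCC[C@]2(C)C(=O)OC | intermediate
21 | methyl (1S,4aS,5R,8aR)-5-[(3R)-5-methoxy-3-methyl-5-oxo-3-(triethylsilyloxy)pentyl]-1,4a-dimethyl-6-oxodecahydronaphthalene-1-carboxylate | COC(=O)C[C@](C)(O[Si](CC)(CC)CC)CC[C@H]1C(=O)CC[C@@H]2[C@]1(C)CCC[C@]2(C)C(=O)OC | intermediate
22 | methyl (1S,4aR,5S,8aR)-5-[(3R)-5-methoxy-3-methyl-5-oxo-3-(triethylsilyloxy)pentyl]-1,4a-dimethyl-6-methylidenedecahydronaphthalene-1-carboxylate | COC(=O)C[C@](C)(O[Si](CC)(CC)CC)CC[C@H]1C(=C)CC[C@@H]2[C@]1(C)CCC[C@]2(C)C(=O)OC | intermediate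
23 | methyl (1S,4aR,5S,8aR)-5-[(3R)-3-hydroxy-5-methoxy-3-methyl-5-oxopentyl]-1,4a-dimethyl-6-methylidenedecahydronaphthalene-1-carboxylate | COC(=O)C[C@](C)(O)CC[C@H]1C(=C)CC[C@@H]2[C@]1(C)CCC[C@]2(C)C(=O)OC | intermediate
24 | disodium salt of 25 | [Na+].[Na+].[O-]C(=O)C[C@](C)(O)CC[C@H]1C(=C)CC[C@@H]2[C@]1(C)CCC[C@]2(C)C(=O)[O-] | intermediate (not isolated)
25 | (1S,4aR,5S,8aR)-5-[(3R)-4-carboxy-3-hydroxy-3-methylbutyl]-1,4a-dimethyl-6-methylidenedecahydronaphthalene-1-carboxylic acid (CNP0126190.2; (13R)-13-hydroxylabd-8(17)-ene-15,19-dioic acid) | OC(=O)C[C@](C)(O)CC[C@H]1C(=C)CC[C@@H]2[C@]1(C)CCC[C@]2(C)C(=O)O | target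

**Step count and risks**

Total: 15 steps. Longest linear sequence: 12 steps (steps 1–5 and 9–15); steps 6–8 make the side-chain fragment.

Steps most likely to fail:

Step 3. Hydride transfer to the α,β-disubstituted enoate may be slow enough that carbonyl hydrosilylation or simple saturation without ring closure takes over, and facial control at the fully substituted enolate carbon may erode. The fallback sets out from aldehyde 3 and returns at keto ester 9; it no longer forms the quaternary C4 in the ring closure. Wittig reaction of 3 with methyl (triphenylphosphoranylidene)acetate would give methyl (E)-5-(1-methyl-2,6-dioxocyclohexyl)pent-2-enoate F1. The same copper hydride reductive aldol cyclisation, now in its established β-monosubstituted form (ligand enantiomer as required), would give methyl (1S,4aS,8aS)-8a-hydroxy-4a-methyl-5-oxodecahydronaphthalene-1-carboxylate F2. Dehydration (SOCl2, pyridine; then DBU to bring the alkene into conjugation) would give methyl (4aS)-4a-methyl-5-oxo-2,3,4,4a,5,6,7,8-octahydronaphthalene-1-carboxylate F3. Reductive methylation (Li, NH3/THF, t-BuOH; then MeI) should set C5–H trans to the C10 methyl by axial protonation and C4 by equatorial attack of MeI anti to that methyl; the C9 ketone is reduced at the same time, giving methyl (1S,4aS,5S,8aR)-5-hydroxy-1,4a-dimethyldecahydronaphthalene-1-carboxylate F4. Dess–Martin oxidation of F4 returns 9.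

Step 5. Hydrogen uptake may stall at the alkene flanked by two quaternary carbons, or delivery may occur partly from the β-face to give the cis-fused isomer. The fallback sets out from alkene 8 and returns at 9 without new compounds. Surface hydrogenation is replaced by a metal-hydride hydrogen-atom-transfer reduction (Mn(dpm)3 [tris(2,2,6,6-tetramethylheptane-3,5-dionato)manganese], PhSiH3, t-BuOOH, i-PrOH, rt). The C5 radical formed by stepwise hydrogen-atom transfer is quenched under product-stability control, which favours the trans-fused decalin regardless of catalyst access to either face, and the ketone and ester are tolerated.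

Step 10. Transmetalation to the alkenylpalladium next to the quaternary C10 may be slow, so that protodezincation or β-hydride elimination consumes the alkylzinc fragment. The fallback sets out from iodide 14 (with triflate 16) and returns at 18, using a boron instead of a zinc nucleophile made by a different route. Dehydroiodination of 14 (DBU, toluene, 80 °C) would give methyl (S)-3-methyl-3-(triethylsilyloxy)pent-4-enoate F5. Hydroboration with 9-borabicyclo[3.3.1]nonane would give methyl (R)-5-(9-borabicyclo[3.3.1]nonan-9-yl)-3-methyl-3-(triethylsilyloxy)pentanoate F6. B-alkyl Suzuki–Miyaura coupling of F6 with 16 (PdCl2(dppf), AsPh3, Cs2CO3, DMF/H2O, rt to 50 °C) would give 18.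

**Further compounds**

F1 | step 3 | methyl (E)-5-(1-methyl-2,6-dioxocyclohexyl)pent-2-enoate | COC(=O)/C=C/CCC1(C)C(=O)CCCC1=O
F2 | step 3 | methyl (1S,4aS,8aS)-8a-hydroxy-4a-methyl-5-oxodecahydronaphthalene-1-carboxylate | O=C1CCC[C@@]2(O)[C@]1(C)CCC[C@@H]2C(=O)OC
F3 | step 3 | methyl (4aS)-4a-methyl-5-oxo-2,3,4,4a,5,6,7,8-octahydronaphthalene-1-carboxylate | COC(=O)C1=C2CCCC(=O)[C@@]2(C)CCC1
F4 | step 3 | methyl (1S,4aS,5S,8aR)-5-hydroxy-1,4a-dimethyldecahydronaphthalene-1-carboxylate | O[C@H]1CCC[C@@H]2[C@]1(C)CCC[C@]2(C)C(=O)OC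
F0 | step 5 | none | none
F5 | step 10 | methyl (S)-3-methyl-3-(triethylsilyloxy)pent-4-enoate | C=C[C@@](C)(O[Si](CC)(CC)CC)CC(=O)OC
F6 | step 10 | methyl (R)-5-(9-borabicyclo[3.3.1]nonan-9-yl)-3-methyl-3-(triethylsilyloxy)pentanoate | COC(=O)C[C@](C)(O[Si](CC)(CC)CC)CCB1C2CCCC1CCC2
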